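The flask poses 3 questions, and one factor answers two of them.

| flask | solid substrate | partner | remark | time |
|---|---|---|---|---|
| dawn | 0.80 M | 3.5 equiv | run made earlier |  |
| noon | 0.40 M | 2.5 equiv | run made earlier |  |
| flask | 0.80 M | 2.50 equiv |  | 6.0 h |

- dawn (time / h: product / %): 0.417: 0; 1.00: 0.8; 2.00: 1.0; 3.00: 1.4; 4.00: 4.7; 6.00: 10.5; 8.00: 19.5
- noon (time / h: product / %): 1.33: 0.2; 3.00: 1.6; 4.00: 3.5; 6.00: 9.8; 8.00: 18.1

(readings scatter by 0.5 percentage points)

* the product standing at 6.0 h, as a percentage of the solid substrate charged
* the change that raises the amount of product at 6.0 h, in percent of the solid substrate charged most ("none" if none brings more than 2 percentage points) (north-west / south-east / south / none)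
* amount of product at 6.0 h, in percent of the solid substrate charged, after south

- solid substrate is a solid; its amount is given per volume of the solution
- the numbers in the tables scatter with a standard deviation of 0.5 percentage points
- steps that have been proposed: open intermediate + second intermediate -> product; partner -> second intermediate; starting material <-> open intermediate; solid substrate <-> starting material
- at the start none of the solid substrate is in solution

- north-west: doubling the solubility of the solid substrate, all else as stated
- south-east: doubling the dissolution coefficient of the solid substrate, all else as stated
- south: doubling the amount of partner, all else as stated

1. First instants, our reckoning: nothing is dissolved at the start, and the dawn run reads 0 % product at 0.417 h. Solid must dissolve and partner must become second intermediate before product can form.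

2. Middle: at 3.00 h the dawn run reads 1.4 % and the noon run 1.6 %, so product is still small in both.

3. End: at 6.00 h the dawn run reads c(product) = 0.0840 M from 2.80 M partner, and the noon run 0.0392 M from 1.00 M. We assume that dissolving does not depend on how much solid lies there, so we compare these concentrations directly.

4. We count doublings of partner. Read from these two runs, c(product) at that time is multiplied by 1.67 per doubling of c(partner): this is the doubling factor, the apparent order in partner written as a factor.

5. This flask has 2.00 M partner, twice the noon run's, so it is one doubling up: 8.19 %. South is one doubling more: 13.7 %, a gain of 5.5 percentage points.

6. The factor 1.67 is less than 2. We guess, without a reading to show it, that doubled solubility doubles the dissolved material and the product, a gain of 8.2 points. We have no figure for a doubled dissolution coefficient, and on this guess we choose north-west.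

The forecast gives 8.2 % (7 % to 10.3 %), north-west, and 13.5 % after south (10.5 % to 16.5 %), taking the reaction as “roughly zero order in loading”.

The flask gives 8.36 %, and north-west is best, with 8.1 points against 5.2 points for south-east and 5.1 points for south.

    open intermediate + second intermediate → product (k = 0.00239 L mol⁻¹ min⁻¹)
    partner → second intermediate (k = 0.00557 min⁻¹)
    starting material ⇌ open intermediate (K = 1.45, k = 0.00739 min⁻¹)
    solid substrate ⇌ starting material, rate k4*(cs4 - [starting material]) while solid is left; crystals form when [starting material] > cs4 (solubility = 0.380 M, k = 0.00330 min⁻¹)

Against the noon reading, this flask's c(product) stands 1.71 times higher for its one doubling, close to the factor of 1.67. The south flask, with 4.00 M partner, is one doubling further, so the factor applied to this flask's result gives 14.0 %. The south flask stands at 13.5 %, which is 1.61 times this flask's product.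

The numbers in the tables stem from a simulated flask on assumed constants; noise was put on by code.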